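**Strategy.** Ring B (the dibromophenol ring; C1' carries the ether oxygen, C6' the hydroxyl) is built, not functionalised. Its four contiguous carbons C2'(H), C3'(Br), C4'(H) and C5'(Br) are C6, C5, C4 and C3 of 3,5-dibromo-2-pyrone. The oxygen-bearing pair C1'/C6' is the C=C of a bis-silyl ketene acetal made from the ring A aryloxyacetic acid. One thermal operation (inverse-demand [4+2] cycloaddition, then loss of CO2 and of silanol) forms the C1'–C2' and C5'–C6' bonds and delivers ring B as its aryl silyl ether. No late bromination or C–O coupling is needed. The precursor is ArO–CH=C(OSitBuMe2)2, Ar = 2,3,4,5-tetrabromo-6-methoxyphenyl.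

Key step: step 5

Remark on stereochemistry: the target is achiral. The only stereocentres in the route are those of the transient intermediates 10 and 11, which should form as racemic mixtures (10 also as endo/exo isomers) and are erased on aromatisation.

Remark on precursor design: both acetal oxygens carry the same silyl group, so the alkene has no E/Z isomers and loss of either oxygen gives the same arene. The acetal is made through the silyl ester because LiN(SiMe3)2 does not form the dianion of a free carboxylic acid.

Step 1
Reactants: 1 guaiacol (2-methoxyphenol)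
Product: 2 3,4,5,6-tetrabromo-2-methoxyphenol
Conditions: Br2 (5 equiv), Fe powder (cat.), CHCl3, 0 °C to reflux
Reagents that add atoms: bromine, BrBr
Why: Electrophilic aromatic bromination: the hydroxyl and methoxy donors activate all four ring positions, and FeBr3 formed in the flask supplies the extra electrophilicity needed for the last, most hindered substitution next to the methoxy group.

Step 2
Reactants: 2 3,4,5,6-tetrabromo-2-methoxyphenol; 3 bromoacetic acid
Product: 4 2-(2,3,4,5-tetrabromo-6-methoxyphenoxy)acetic acid
Conditions: NaOH (aq), H2O–iPrOH, reflux, 3 added in portions; then HCl to pH 1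
Reagents that add atoms: none
Why: Williamson ether synthesis: the phenoxide of 2 displaces bromide from bromoacetate in an SN2 reaction, and the aqueous alkali hydrolyses any glycolate ester by-products back to the carboxylate, so only the aryloxyacetic acid should precipitate on acidification.

Step 3
Reactants: 4 2-(2,3,4,5-tetrabromo-6-methoxyphenoxy)acetic acid
Product: 6 1,1-bis(tert-butyldimethylsilyloxy)-2-(2,3,4,5-tetrabromo-6-methoxyphenoxy)ethene, via tert-butyldimethylsilyl ester 5 (not isolated)
Conditions: LiN(SiMe3)2 (1.0 equiv), THF, 0 °C; TBSCl (2.4 equiv), DMPU, rt; then LiN(SiMe3)2 (1.3 equiv), −78 to 0 °C; pentane, filtration under Ar, used crude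
Reagents that add atoms: tert-butyldimethylsilyl chloride, CC(C)(C)[Si](C)(C)Cl
Why: Enolisation with internal silyl quench, as in the first stage of an Ireland–Claisen rearrangement: the lithium carboxylate is silylated to ester 5, whose C–H, acidified by the aryloxy group, is removed by LiN(SiMe3)2, and the enolate is trapped on oxygen by the TBSCl already present before it can lose silanolate.

Step 4
Reactants: 7 coumalic acid (2-oxo-2H-pyran-5-carboxylic acid)
Product: 9 3,5-dibromo-2H-pyran-2-one, via 5-bromo-2H-pyran-2-one 8 (not isolated)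
Conditions: NBS (2.5 equiv), LiOAc (cat.), MeCN–H2O, rt
Reagents that add atoms: N-bromosuccinimide, O=C1CCC(=O)N1Br
Why: Hunsdiecker-type bromodecarboxylation: ipso attack of electrophilic bromine at C5 (cation stabilised by the ring oxygen) is followed by loss of CO2 to give 8, and a second equivalent of NBS then brominates C3, the remaining nucleophilic position of the 2-pyrone.

Step 5
Reactants: 6 1,1-bis(tert-butyldimethylsilyloxy)-2-(2,3,4,5-tetrabromo-6-methoxyphenoxy)ethene; 9 3,5-dibromo-2H-pyran-2-one
Product: 12 tert-butyl[2,4-dibromo-6-(2,3,4,5-tetrabromo-6-methoxyphenoxy)phenoxy]dimethylsilane, via bridged lactone 10 (not isolated), via cyclohexadiene bis-silyl ketal 11 (not isolated)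
Conditions: 9 (1.5 equiv), PhMe, 110 °C, sealed tube, Ar
Reagents that add atoms: none
Why: The electron-rich C=C of 6 adds to the electron-poor diene of 9 in an inverse-demand Diels–Alder reaction that is probably highly asynchronous, the nucleophilic CH(OAr) carbon bonding to the electrophilic C6 and the acetal carbon closing onto C3 to give bridged lactone 10. Retro-[4+2] loss of CO2 then gives diene 11, in which the only sp3 hydrogen sits on the aryloxy-bearing carbon, so ionisation of one C–OSi bond to an O-silylated arenium ion and loss of that proton can only expel silanol and leave the 1-aryloxy-2-silyloxy arene 12. The closest known reactions are the cycloadditions of 3,5-dibromo-2-pyrone with enol ethers and those of 2-pyrones with 1,1-dialkoxyethenes that end in loss of CO2 and alcohol to give alkoxyarenes. Ring B is closed as a six-membered carbocycle by the [4+2] event, which forms C1'–C2' and C5'–C6', and is made aromatic by the two eliminations. No stereocentre survives, so no stereocontrol is needed. The one selectivity required is regiochemical (silyloxy carbon next to C3–Br, aryloxy carbon next to C6–H), and it should be secured by the polarisation of 6, whose two silyloxy donors sit on one terminus, matched with the larger LUMO coefficient at C6 of the pyrone.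

Step 6
Reactants: 12 tert-butyl[2,4-dibromo-6-(2,3,4,5-tetrabromo-6-methoxyphenoxy)phenoxy]dimethylsilane
Product: 13 2,4-dibromo-6-(2,3,4,5-tetrabromo-6-methoxyphenoxy)phenol
Conditions: Bu4NF (1.1 equiv), AcOH (1.1 equiv), THF, 0 °C
Reagents that add atoms: none
Why: Fluoride-mediated cleavage of an aryl silyl ether, driven by the Si–F bond and the good dibromophenoxide leaving group; the acetic acid buffer protonates the phenoxide at once, which guards against Smiles rearrangement or intramolecular SNAr onto ring A.

**Compound list**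

1 | guaiacol (2-methoxyphenol) | COc1ccccc1O | starting material
2 | 3,4,5,6-tetrabromo-2-methoxyphenol | COc1c(O)c(Br)c(Br)c(Br)c1Br | intermediate
3 | bromoacetic acid | OC(=O)CBr | starting material
4 | 2-(2,3,4,5-tetrabromo-6-methoxyphenoxy)acetic acid | COc1c(Br)c(Br)c(Br)c(Br)c1OCC(=O)O | intermediate
5 | tert-butyldimethylsilyl 2-(2,3,4,5-tetrabromo-6-methoxyphenoxy)acetate (not isolated) | COc1c(Br)c(Br)c(Br)c(Br)c1OCC(=O)O[Si](C)(C)C(C)(C)C | intermediate
6 | 1,1-bis(tert-butyldimethylsilyloxy)-2-(2,3,4,5-tetrabromo-6-methoxyphenoxy)ethene | COc1c(Br)c(Br)c(Br)c(Br)c1OC=C(O[Si](C)(C)C(C)(C)C)O[Si](C)(C)C(C)(C)C | intermediate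
7 | coumalic acid (2-oxo-2H-pyran-5-carboxylic acid) | O=C(O)c1ccc(=O)oc1 | starting material
8 | 5-bromo-2H-pyran-2-one (not isolated) | O=c1ccc(Br)co1 | intermediate
9 | 3,5-dibromo-2H-pyran-2-one | O=c1occ(Br)cc1Br | intermediate
10 | 4,6-dibromo-8,8-bis(tert-butyldimethylsilyloxy)-7-(2,3,4,5-tetrabromo-6-methoxyphenoxy)-2-oxabicyclo[2.2.2]oct-5-en-3-one, racemic, mixture of C7 epimers (not isolated) | O=C1OC2C(Br)=CC1(Br)C(O[Si](C)(C)C(C)(C)C)(O[Si](C)(C)C(C)(C)C)C2Oc1c(OC)c(Br)c(Br)c(Br)c1Br | intermediate
11 | 2,4-dibromo-1,1-bis(tert-butyldimethylsilyloxy)-6-(2,3,4,5-tetrabromo-6-methoxyphenoxy)cyclohexa-2,4-diene, racemic (not isolated) | BrC1=CC(Br)=CC(Oc2c(OC)c(Br)c(Br)c(Br)c2Br)C1(O[Si](C)(C)C(C)(C)C)O[Si](C)(C)C(C)(C)C | intermediate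
12 | tert-butyl[2,4-dibromo-6-(2,3,4,5-tetrabromo-6-methoxyphenoxy)phenoxy]dimethylsilane | COc1c(Br)c(Br)c(Br)c(Br)c1Oc1cc(Br)cc(Br)c1O[Si](C)(C)C(C)(C)C | intermediate
13 | 2,4-dibromo-6-(2,3,4,5-tetrabromo-6-methoxyphenoxy)phenol | COc1c(Br)c(Br)c(Br)c(Br)c1Oc1cc(Br)cc(Br)c1O | target

Total step count: 6
Longest linear sequence: 5 steps (steps 1, 2, 3, 5, 6)

**Steps most likely to fail, riskiest first**

Step 5. The two-bond union may not complete. Bond formation between the fully substituted acetal carbon and the brominated C3 may be slowed sterically, so that conjugate addition at C6 followed by silyl transfer and opening of the pyrone, or thermal desilylation of the acetal, outruns ring closure. Addition in the reverse orientation would exchange the positions of the two oxygens on ring B. The fallback gives up the pyrone disconnection; it sets out from 2 and comes back at 13. The phenoxide of 2 is arylated with 2-fluorobenzaldehyde by SNAr (Cs2CO3, DMF, 120 °C) to give 2-(2,3,4,5-tetrabromo-6-methoxyphenoxy)benzaldehyde F1. Baeyer–Villiger oxidation of the Dakin type (mCPBA, CH2Cl2, rt) should give 2-(2,3,4,5-tetrabromo-6-methoxyphenoxy)phenyl formate F2. Methanolysis (MeOH, cat. HCl) frees 2-(2,3,4,5-tetrabromo-6-methoxyphenoxy)phenol F3. Bromination of F3 (Br2, 2.0 equiv, AcOH, 0 °C to rt) is directed by the free hydroxyl to its ortho and para positions, which are exactly C5' and C3'; ring A has no hydrogen left, so this should give 13.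

Step 3. The silyl ester enolate may lose silanolate to form an aryloxyketene before it is silylated, silylation may occur on carbon, or the acetal may hydrolyse during isolation. The fallback sets out from 4 and comes back at 13, bypassing 6 and 12. The acid is deprotonated twice (LiN(iPr)2, 2.2 equiv, THF, −78 to 0 °C) to dilithium 2-(2,3,4,5-tetrabromo-6-methoxyphenoxy)ethene-1,1-diolate F4, which carries no leaving group on oxygen. Quenching with Me3SiCl at −78 °C gives 1,1-bis(trimethylsilyloxy)-2-(2,3,4,5-tetrabromo-6-methoxyphenoxy)ethene F5, which is freed from salts by pentane filtration and not purified. Heating crude F5 with 9 in PhMe at 100 °C should pass through the trimethylsilyl bridged lactone F6 and the trimethylsilyl cyclohexadiene ketal F7 to [2,4-dibromo-6-(2,3,4,5-tetrabromo-6-methoxyphenoxy)phenoxy]trimethylsilane F8. Work-up with dilute HCl in THF hydrolyses F8 to 13.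

Step 2. SN2 attack by the hindered, weakly basic phenoxide may be slow while bromoacetate is consumed by hydrolysis. The fallback sets out from 2 and comes back at 4. It uses a Mitsunobu reaction (methyl glycolate, PPh3, DIAD, THF, 0 °C to rt), in which the acidic phenol is an ideal pronucleophile and the electrophile is an alkoxyphosphonium ion in an anhydrous medium. This should give methyl 2-(2,3,4,5-tetrabromo-6-methoxyphenoxy)acetate F9, which is saponified (LiOH, THF–H2O, rt; then HCl) to 4.

**Further compounds**

F1 | step 5 | 2-(2,3,4,5-tetrabromo-6-methoxyphenoxy)benzaldehyde | COc1c(Br)c(Br)c(Br)c(Br)c1Oc1ccccc1C=O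
F2 | step 5 | 2-(2,3,4,5-tetrabromo-6-methoxyphenoxy)phenyl formate | COc1c(Br)c(Br)c(Br)c(Br)c1Oc1ccccc1OC=O
F3 | step 5 | 2-(2,3,4,5-tetrabromo-6-methoxyphenoxy)phenol | COc1c(Br)c(Br)c(Br)c(Br)c1Oc1ccccc1O
F4 | step 3 | dilithium 2-(2,3,4,5-tetrabromo-6-methoxyphenoxy)ethene-1,1-diolate | COc1c(Br)c(Br)c(Br)c(Br)c1OC=C([O-])[O-].[Li+].[Li+]
F5 | step 3 | 1,1-bis(trimethylsilyloxy)-2-(2,3,4,5-tetrabromo-6-methoxyphenoxy)ethene | COc1c(Br)c(Br)c(Br)c(Br)c1OC=C(O[Si](C)(C)C)O[Si](C)(C)C
F6 | step 3 | 4,6-dibromo-7-(2,3,4,5-tetrabromo-6-methoxyphenoxy)-8,8-bis(trimethylsilyloxy)-2-oxabicyclo[2.2.2]oct-5-en-3-one, racemic, mixture of C7 epimers | O=C1OC2C(Br)=CC1(Br)C(O[Si](C)(C)C)(O[Si](C)(C)C)C2Oc1c(OC)c(Br)c(Br)c(Br)c1Br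
F7 | step 3 | 2,4-dibromo-6-(2,3,4,5-tetrabromo-6-methoxyphenoxy)-1,1-bis(trimethylsilyloxy)cyclohexa-2,4-diene, racemic | BrC1=CC(Br)=CC(Oc2c(OC)c(Br)c(Br)c(Br)c2Br)C1(O[Si](C)(C)C)O[Si](C)(C)C
F8 | step 3 | [2,4-dibromo-6-(2,3,4,5-tetrabromo-6-methoxyphenoxy)phenoxy]trimethylsilane | COc1c(Br)c(Br)c(Br)c(Br)c1Oc1cc(Br)cc(Br)c1O[Si](C)(C)C
F9 | step 2 | methyl 2-(2,3,4,5-tetrabromo-6-methoxyphenoxy)acetate | COC(=O)COc1c(OC)c(Br)c(Br)c(Br)c1Br
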